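The oxepine ring (O1, C2, C3, C4, C5, C5a, C9a) is reduced to a pyran by excising C4, which lies between C3 (whose exocyclic CH2 is a former methyl group) and benzylic C5. The key operation therefore inserts one carbon into the ring alkene of a 3-methyl-2H-chromene. Dibromocarbene forms a ring-fused gem-dibromocyclopropane; silver-assisted opening of the shared bond enlarges the pyran to the oxepine, and loss of a methyl proton sets the exocyclic methylene and the C4=C5 alkene. The precursor is 3-methyl-6-(silyloxymethyl)-2H-chromene, made by ring-closing metathesis. Debromination, desilylation and stearoylation complete the route.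

Key step: step 6

Remark: benzoxepine atoms are numbered O1, C2, C3, C4, C5, C5a, C6–C9, C9a throughout. The target has no stereocentre; the only stereocentres on the route are the two ring-fusion carbons of adduct 9 (necessarily cis, racemic), and they are erased in the same step.

Step 1
Reactants: 1 methyl 3-formyl-4-hydroxybenzoate; 2 3-chloro-2-methylprop-1-ene
Product: 3 methyl 3-formyl-4-[(2-methylprop-2-en-1-yl)oxy]benzoate
Conditions: K2CO3, KI (cat.), DMF, 60 °C
Reagents that add atoms: 3-chloro-2-methylprop-1-ene (compound 2), C=C(C)CCl
Why: Williamson ether synthesis, in which the carbonate-generated phenoxide of the acidic ortho-formyl phenol displaces the allylic chloride (iodide-assisted SN2) and no stereocentre is formed.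

Step 2
Reactants: 3 methyl 3-formyl-4-[(2-methylprop-2-en-1-yl)oxy]benzoate
Product: 4 methyl 3-ethenyl-4-[(2-methylprop-2-en-1-yl)oxy]benzoate
Conditions: Ph3PCH3Br, NaN(SiMe3)2, THF, 0 °C; then 3, −78 °C → rt
Reagents that add atoms: methyltriphenylphosphonium bromide, C[P+](c1ccccc1)(c1ccccc1)c1ccccc1.[Br-]
Why: Wittig methylenation, in which the non-stabilised ylide attacks the aldehyde far faster than the methyl benzoate and the silylamide base leaves only a non-nucleophilic amine, so the ester should not be transesterified.

Step 3
Reactants: 4 methyl 3-ethenyl-4-[(2-methylprop-2-en-1-yl)oxy]benzoate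
Product: 5 methyl 3-methyl-2H-chromene-6-carboxylate
Conditions: second-generation Grubbs catalyst, RuCl2(=CHPh)(PCy3)(H2IMes) (3 mol %), CH2Cl2 (0.02 M), 40 °C
Reagents that add atoms: none
Why: Ring-closing metathesis, in which the ruthenium carbene loads at the styrene and closes onto the 1,1-disubstituted allyl ether to give the six-membered trisubstituted alkene with loss of ethene.

Step 4
Reactants: 5 methyl 3-methyl-2H-chromene-6-carboxylate
Product: 6 (3-methyl-2H-chromen-6-yl)methanol
Conditions: LiAlH4, THF, 0 °C; aqueous potassium sodium tartrate work-up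
Reagents that add atoms: none
Why: Hydride reduction of an aryl ester to the benzylic alcohol, the isolated styrenyl alkene and the allyl aryl ether being inert to LiAlH4 at this temperature.

Step 5
Reactants: 6 (3-methyl-2H-chromen-6-yl)methanol
Product: 7 triisopropyl[(3-methyl-2H-chromen-6-yl)methoxy]silane (3-methyl-6-[(triisopropylsilyloxy)methyl]-2H-chromene)
Conditions: iPr3SiCl, imidazole, DMF, rt
Reagents that add atoms: triisopropylsilyl chloride, CC(C)[Si](Cl)(C(C)C)C(C)C
Why: Imidazole-promoted silylation of a primary alcohol, giving a bulky silyl ether that keeps alkoxide away from the carbene and should tolerate tert-butoxide, silver ion and tin hydride, while leaving the arene electronically neutral for the next step.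

Step 6
Reactants: 7 triisopropyl[(3-methyl-2H-chromen-6-yl)methoxy]silane; 8 bromoform
Product: 11 4-bromo-3-methylene-7-[(triisopropylsilyloxy)methyl]-2,3-dihydro-1-benzoxepine, via dibromocyclopropane adduct 9 (not isolated), via bromoallyl cation 10 (not isolated)
Conditions: CHBr3, KOtBu, pentane, −10 °C → rt; filtration through Celite and solvent exchange without purification; then AgBF4, 2,6-di-tert-butyl-4-methylpyridine, CH2Cl2, 0 → 40 °C, dark
Reagents that add atoms: bromoform (compound 8), BrC(Br)Br
Why: Singlet dibromocarbene, formed from bromoform by α-elimination, adds in a concerted [2+1] cheletropic manner to the only alkene of 7, an electron-rich trisubstituted styrene, which closes the cyclopropane and creates the C3–C4 and C4–C5 bonds of the future oxepine (adduct 9). Silver ion then pulls off the bromide that sits over the pyran ring while the shared cyclopropane bond opens in a disrotatory two-electron electrocyclic process, so the seven-membered ring results from enlargement of the pyran by cleavage of the ring-fusion bond and not from an end-to-end cyclisation. The resulting allyl cation 10 is supported at C3 by the methyl group and at C5 by the arene and its ortho ring oxygen, and it gives up a methyl proton to the hindered pyridine to deliver the 2-bromo-1,3-diene. The sequence belongs to the known dihalocarbene addition and silver-assisted gem-dihalocyclopropane ring expansion of cyclic alkenes. The two stereocentres of 9 are cis by necessity and are destroyed on opening, so no stereocontrol is required. The selectivity needed is proton loss from the methyl group instead of loss from C2 or capture of the cation; this is secured because the methyl hydrogens are the most accessible to a bulky base, removal of a C2 proton would force a planar 8π 1-benzoxepine, and tert-butanol and KBr are removed before AgBF4 with its non-nucleophilic counter-ion is added.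

Step 7
Reactants: 11 4-bromo-3-methylene-7-[(triisopropylsilyloxy)methyl]-2,3-dihydro-1-benzoxepine
Product: 12 triisopropyl[(3-methylene-2,3-dihydro-1-benzoxepin-7-yl)methoxy]silane
Conditions: Bu3SnH (slow addition), Pd(PPh3)4 (5 mol %), THF, rt
Reagents that add atoms: none
Why: Palladium-catalysed hydrodehalogenation of an alkenyl bromide, in which zerovalent palladium inserts into the C4–Br bond, the tin hydride transfers hydride to palladium and reductive elimination forms the C4–H bond under neutral conditions that should leave the diene and the silyl ether untouched.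

Step 8
Reactants: 12 triisopropyl[(3-methylene-2,3-dihydro-1-benzoxepin-7-yl)methoxy]silane
Product: 13 (3-methylene-2,3-dihydro-1-benzoxepin-7-yl)methanol
Conditions: Bu4NF, THF, 0 °C → rt
Reagents that add atoms: none
Why: Fluoride-induced cleavage of the Si–O bond (silyl ether deprotection), for which no other group in the molecule is reactive at this mild basicity.

Step 9
Reactants: 13 (3-methylene-2,3-dihydro-1-benzoxepin-7-yl)methanol; 14 stearoyl chloride (octadecanoyl chloride)
Product: 15 (3-methylene-2,3-dihydro-1-benzoxepin-7-yl)methyl octadecanoate (target)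
Conditions: Et3N, DMAP (cat.), CH2Cl2, 0 °C → rt
Reagents that add atoms: octadecanoyl chloride (compound 14), CCCCCCCCCCCCCCCCCC(=O)Cl
Why: DMAP-catalysed acylation of a primary benzylic alcohol by an acid chloride (nucleophilic acyl substitution), with the amine buffer protecting the acid-sensitive diene and the p-alkoxybenzylic ester from ionisation.

Compound list
1 | methyl 3-formyl-4-hydroxybenzoate | COC(=O)c1ccc(O)c(C=O)c1 | starting material
2 | 3-chloro-2-methylprop-1-ene | C=C(C)CCl | starting material
3 | methyl 3-formyl-4-[(2-methylprop-2-en-1-yl)oxy]benzoate | COC(=O)c1ccc(OCC(C)=C)c(C=O)c1 | intermediate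
4 | methyl 3-ethenyl-4-[(2-methylprop-2-en-1-yl)oxy]benzoate | COC(=O)c1ccc(OCC(C)=C)c(C=C)c1 | intermediate
5 | methyl 3-methyl-2H-chromene-6-carboxylate | COC(=O)c1ccc2OCC(C)=Cc2c1 | intermediate
6 | (3-methyl-2H-chromen-6-yl)methanol | CC1=Cc2cc(CO)ccc2OC1 | intermediate
7 | triisopropyl[(3-methyl-2H-chromen-6-yl)methoxy]silane | CC1=Cc2cc(CO[Si](C(C)C)(C(C)C)C(C)C)ccc2OC1 | intermediate
8 | bromoform | BrC(Br)Br | starting material
9 | 1,1-dibromo-1a-methyl-6-[(triisopropylsilyloxy)methyl]-1,1a,2,7b-tetrahydrocyclopropa[c]chromene, cis ring fusion, racemic (one enantiomer drawn) | C[C@]12COc3ccc(CO[Si](C(C)C)(C(C)C)C(C)C)cc3[C@H]1C2(Br)Br | intermediate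
10 | 4-bromo-3-methyl-7-[(triisopropylsilyloxy)methyl]-2,3-dihydro-1-benzoxepin-3-ylium tetrafluoroborate (allyl cation delocalised over C3, C4 and C5) | C[C+]1COc2ccc(CO[Si](C(C)C)(C(C)C)C(C)C)cc2C=C1Br.F[B-](F)(F)F | intermediate
11 | 4-bromo-3-methylene-7-[(triisopropylsilyloxy)methyl]-2,3-dihydro-1-benzoxepine | C=C1COc2ccc(CO[Si](C(C)C)(C(C)C)C(C)C)cc2C=C1Br | intermediate
12 | triisopropyl[(3-methylene-2,3-dihydro-1-benzoxepin-7-yl)methoxy]silane | C=C1C=Cc2cc(CO[Si](C(C)C)(C(C)C)C(C)C)ccc2OC1 | intermediate
13 | (3-methylene-2,3-dihydro-1-benzoxepin-7-yl)methanol | C=C1C=Cc2cc(CO)ccc2OC1 | intermediate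
14 | stearoyl chloride (octadecanoyl chloride) | CCCCCCCCCCCCCCCCCC(=O)Cl | starting material
15 | (3-methylene-2,3-dihydro-1-benzoxepin-7-yl)methyl octadecanoate | C=C1C=Cc2cc(COC(=O)CCCCCCCCCCCCCCCCC)ccc2OC1 | target

Total step count: 9. Longest linear sequence: 9 steps (1 to 15).

Steps most likely to fail

Step 6. The allyl cation may lose its proton at C2 instead of at the methyl group, or may be intercepted or oligomerise, so that ring enlargement does not end in the exocyclic diene. The fallback gives up the ring expansion and forms the C4=C5 bond by olefination. It sets out from 1, which is O-alkylated with an excess of 3-chloro-2-(chloromethyl)prop-1-ene (K2CO3, DMF) to give methyl 4-{[2-(chloromethyl)prop-2-en-1-yl]oxy}-3-formylbenzoate F1. Heating with PPh3 in toluene should give [2-({2-formyl-4-(methoxycarbonyl)phenoxy}methyl)prop-2-en-1-yl]triphenylphosphonium chloride F2. NaOMe in MeOH at high dilution generates methyl 3-formyl-4-({2-[(triphenylphosphoranylidene)methyl]prop-2-en-1-yl}oxy)benzoate F3, which closes on the ortho aldehyde by intramolecular Wittig olefination, the established way from salicylaldehydes to 2,3-dihydro-1-benzoxepines. The product is methyl 3-methylene-2,3-dihydro-1-benzoxepine-7-carboxylate F4. Reduction with LiAlH4 in THF at 0 °C gives alcohol 13, where the route is rejoined before step 9.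

Step 7. Palladium hydride may move the exocyclic double bond into the ring, or tin hydride may add across the diene. The fallback replaces the catalytic reduction by halogen–metal exchange. It sets out from 11, which with tert-butyllithium (2 equiv, THF/Et2O, −78 °C) should give {3-methylene-7-[(triisopropylsilyloxy)methyl]-2,3-dihydro-1-benzoxepin-4-yl}lithium F5. Protonation with MeOH at −78 °C returns the route to 12.

Step 3. Ring closure onto the 1,1-disubstituted alkene may be slow, so that styrene homodimerisation or ruthenium-hydride alkene migration takes over. The fallback forms the chromene by the known vinylphosphonium annulation of salicylaldehydes instead of by metathesis. It sets out from 1, whose sodium phenoxide (NaH, DMF) adds to triphenyl(prop-1-en-2-yl)phosphonium bromide to give methyl 3-formyl-4-[2-(triphenylphosphoranylidene)propoxy]benzoate F6. This ylide closes on the ortho aldehyde by intramolecular Wittig olefination on warming and comes back to the route at 5.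

Further compounds
F1 | step 6 | methyl 4-{[2-(chloromethyl)prop-2-en-1-yl]oxy}-3-formylbenzoate | COC(=O)c1ccc(OCC(=C)CCl)c(C=O)c1
F2 | step 6 | [2-({2-formyl-4-(methoxycarbonyl)phenoxy}methyl)prop-2-en-1-yl]triphenylphosphonium chloride | COC(=O)c1ccc(OCC(=C)C[P+](c2ccccc2)(c2ccccc2)c2ccccc2)c(C=O)c1.[Cl-]
F3 | step 6 | methyl 3-formyl-4-({2-[(triphenylphosphoranylidene)methyl]prop-2-en-1-yl}oxy)benzoate | COC(=O)c1ccc(OCC(=C)C=P(c2ccccc2)(c2ccccc2)c2ccccc2)c(C=O)c1
F4 | step 6 | methyl 3-methylene-2,3-dihydro-1-benzoxepine-7-carboxylate | COC(=O)c1ccc2OCC(=C)C=Cc2c1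
F5 | step 7 | {3-methylene-7-[(triisopropylsilyloxy)methyl]-2,3-dihydro-1-benzoxepin-4-yl}lithium | [Li]C1=Cc2cc(CO[Si](C(C)C)(C(C)C)C(C)C)ccc2OCC1=C
F6 | step 3 | methyl 3-formyl-4-[2-(triphenylphosphoranylidene)propoxy]benzoate | COC(=O)c1ccc(OCC(C)=P(c2ccccc2)(c2ccccc2)c2ccccc2)c(C=O)c1
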